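Abbreviations and numbering: TBS = tert-butyldimethylsilyl, TMS = trimethylsilyl. Flavonoid numbering is used throughout (O1, C2, C3, C4, C4a, C5–C8, C8a; primed atoms = ring B). O3 is the oxygen on C3.

## Retrosynthetic overview

1. The target is the 2,3-trans (2R,3R)-dihydroflavonol. The last operation removes three identical TBS groups from 3-O, 5-O and 4′-O.
2. Ring C (O1–C2–C3–C4–C4a–C8a) comes from a catalytic asymmetric contraction of the seven-membered ring O1–C2–O3–C3=C4–C4a–C8a of a 5-silyloxy-2H-1,3-benzodioxepine. C2 moves from O3 to C3, which makes the C2–C3 bond and both stereocentres, and the expelled ring oxygen becomes the 3-OH.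
3. Enabling feature: C2 is bound to O1 and to the para-oxygenated guaiacyl ring B, so at the acetal level it ionises to a strongly stabilised oxocarbenium ion. Its neighbour C3 is the α-carbon of the C4 aryl ketone and carries the oxygen (3-OH) that can serve as second acetal oxygen and tether.
4. The dioxepine ring is the cyclic acetal of O-TBS-vanillin with an ω,2′-dihydroxyacetophenone (phenol O1–H plus C3–OH), followed by enol silylation.
5. The A-ring piece comes from 2′,6′-dihydroxy-4′-methoxyacetophenone by O-prenylation, silylation of the other OH, a para-Claisen–Cope shift (prenyl to C6, frees exactly O1–H) and enolate hydroxylation. Ring order: A and B are bought, then the dioxepine ring, then ring C.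

Key step: step 8

Assumption: the sense of induction of the chiral acid on this new substrate class cannot be predicted with confidence. Both enantiomers of the catalyst are equally available; which one delivers the (2R,3R) series is to be established on the first run.

## Route

Step 1
Reactants: 1 2′,6′-dihydroxy-4′-methoxyacetophenone; 2 3-methylbut-2-en-1-ol (prenol)
Product: 3 1-[2-hydroxy-4-methoxy-6-(3-methylbut-2-enyloxy)phenyl]ethanone
Conditions: PPh3, DIAD, THF, 0 °C → rt
Reagents that add atoms: none
Why: Mitsunobu etherification alkylates the acidic phenol on oxygen only (no C-prenylation of the electron-rich ring) and should stop at the mono-ether because the second OH is held in a hydrogen bond to the ketone; the two OH groups of 1 are equivalent, so no regiochemical question arises.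

Step 2
Reactants: 3 1-[2-hydroxy-4-methoxy-6-(3-methylbut-2-enyloxy)phenyl]ethanone
Product: 4 1-[2-(TBSO)-4-methoxy-6-(3-methylbut-2-enyloxy)phenyl]ethanone
Conditions: TBSOTf, 2,6-lutidine, CH2Cl2, 0 °C
Reagents that add atoms: TBSOTf, CC(C)(C)[Si](C)(C)OS(=O)(=O)C(F)(F)F
Why: Silyl triflate silylation of a chelated, hindered phenol is standard protection chemistry, and it marks this oxygen as the later 5-OH while the prenyl ether and the ketone stay untouched under lutidine buffering.

Step 3
Reactants: 4 1-[2-(TBSO)-4-methoxy-6-(3-methylbut-2-enyloxy)phenyl]ethanone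
Product: 7 1-[2-(TBSO)-6-hydroxy-4-methoxy-3-(3-methylbut-2-enyl)phenyl]ethanone, via ortho-dienone 5 (not isolated), via para-dienone 6 (not isolated)
Conditions: PhNEt2, 200 °C, Ar, sealed tube
Reagents that add atoms: none
Why: Tandem aromatic Claisen–Cope (para-Claisen) rearrangement: the first [3,3] shift gives the crowded ortho-dienone 5, whose 1,1-dimethylallyl group moves on by a second [3,3] shift to the para carbon (6) before enolisation, so a normal prenyl group ends between OMe and OTBS (later C6) and exactly the phenol that becomes O1 is freed, a course with close precedent for 2-prenyloxy-4,6-dialkoxyacetophenones.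

Step 4
Reactants: 7 1-[2-(TBSO)-6-hydroxy-4-methoxy-3-(3-methylbut-2-enyl)phenyl]ethanone
Product: 8 2-hydroxy-1-[2-(TBSO)-6-hydroxy-4-methoxy-3-(3-methylbut-2-enyl)phenyl]ethanone
Conditions: NaHMDS (2.3 equiv), THF, −78 °C; 2-(phenylsulfonyl)-3-phenyloxaziridine, −78 °C; AcOH quench at −78 °C
Reagents that add atoms: 2-(phenylsulfonyl)-3-phenyloxaziridine, O=S(=O)(c1ccccc1)N1OC1c1ccccc1
Why: Davis enolate oxidation: two equivalents of amide base give the phenoxide–enolate dianion familiar from o-hydroxyacetophenone chemistry, the N-sulfonyloxaziridine transfers oxygen to the enolate carbon only and leaves the trisubstituted alkene alone (unlike a peracid), and the cold acidic quench forestalls silyl migration.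

Step 5
Reactants: 9 vanillin
Product: 10 4-(TBSO)-3-methoxybenzaldehyde
Conditions: TBSCl, imidazole, DMF, rt
Reagents that add atoms: TBSCl, CC(C)(C)[Si](C)(C)Cl
Why: Routine imidazole-promoted silylation of a phenol, chosen so that all persistent silyl groups of the later intermediates are the same and any silyl exchange is degenerate.

Step 6
Reactants: 8 2-hydroxy-1-[2-(TBSO)-6-hydroxy-4-methoxy-3-(3-methylbut-2-enyl)phenyl]ethanone; 10 4-(TBSO)-3-methoxybenzaldehyde
Product: 12 (±)-6-(TBSO)-2-[4-(TBSO)-3-methoxyphenyl]-8-methoxy-7-(3-methylbut-2-enyl)-2H-1,3-benzodioxepin-5(4H)-one, via bis-TMS ether 11 (not isolated)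
Conditions: (i) TMSCl, Et3N, CH2Cl2, 0 °C; filter, concentrate; (ii) 10, TMSOTf (10 mol %), CH2Cl2 (0.02 M), −78 °C; pyridine quench
Reagents that add atoms: TMSCl, C[Si](C)(C)Cl (its silyl groups are carried by 11 only)
Why: Noyori acetalisation (bis-silyl ether + aldehyde, catalytic TMSOTf) is driven by disiloxane formation at a temperature at which the ketone cannot enolise, the O–C=C–C–C–O spacer with its cis (aromatic) bond has the geometry of the diols that close seven-membered acetals readily, and the new acetal stereocentre forms as a racemate, which is harmless because step 8 erases it.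

Step 7
Reactants: 12 (±)-6-(TBSO)-2-[4-(TBSO)-3-methoxyphenyl]-8-methoxy-7-(3-methylbut-2-enyl)-2H-1,3-benzodioxepin-5(4H)-one
Product: 13 (±)-5,6-bis(TBSO)-2-[4-(TBSO)-3-methoxyphenyl]-8-methoxy-7-(3-methylbut-2-enyl)-2H-1,3-benzodioxepine
Conditions: KHMDS (1.15 equiv), THF, −78 °C; TBSOTf (1.1 equiv), −78 °C; filtration through Et3N-deactivated silica
Reagents that add atoms: TBSOTf, CC(C)(C)[Si](C)(C)OS(=O)(=O)C(F)(F)F
Why: Kinetic enolisation of the α-alkoxy ketone and O-silylation of the potassium enolate (enol silane formation): only the ring CH2 is acidic, the ring permits only the endocyclic cis geometry that holds O3 cis to the aryl carbon C4a, and the slight excess of base leaves no free silyl triflate to ionise the acetal.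

Step 8
Reactants: 13 (±)-5,6-bis(TBSO)-2-[4-(TBSO)-3-methoxyphenyl]-8-methoxy-7-(3-methylbut-2-enyl)-2H-1,3-benzodioxepine
Product: 15 (2R,3R)-3,5-bis(TBSO)-2-[4-(TBSO)-3-methoxyphenyl]-7-methoxy-6-(3-methylbut-2-enyl)-2,3-dihydro-4H-chromen-4-one, via ring-opened oxocarbenium ion 14 (not isolated)
Conditions: IDPi (confined BINOL-derived imidodiphosphorimidate, N-triflyl core, bulky 3,3′-aryl groups; 5 mol % of the enantiomer that delivers (2R,3R)-15), toluene, −60 °C; Et3N quench
Reagents that add atoms: none
Why: Proposed new method: the silylium–IDPi ion pair (formed when the acid protodesilylates a few per cent of 13) silylates the enol-type acetal oxygen O3, the C2–O3 bond ionises because C2 is flanked by O1 and the para-silyloxy guaiacyl ring, C3 of the (E)-1,2-bis(silyloxy)alkene in the aryloxocarbenium ion 14 attacks C2, and the C4 silyloxycarbenium ion returns its TBS group to the anion, so C2 has formally moved from O3 to C3 and the seven-membered ring has expelled O3 as the 3-OTBS group. The closest known reaction types are the Mukaiyama aldol addition of enol silanes to acetals under silylium/chiral-counteranion catalysis, the Petasis–Ferrier rearrangement and the Lewis-acid O-to-C rearrangement of anomeric enol ethers; new are the 1,2-topology and the contraction of a 1,3-benzodioxepine. Ring C closes in a 6-(enolendo)-endo-trig mode, equivalent to a disrotatory 6π closure of the 2-oxoniatriene C2=O1(+)–C8a=C4a–C4=C3. The relative configuration follows from geometry: the former ring leaves O3 cis to C4a ("inside") while the aryl group of the (E)-oxocarbenium ion is "outside", and inside/outside termini give the 2,3-trans product, which is also the more stable diequatorial isomer. The absolute configuration at C2, and through the trans closure at C3, is set by the confined chiral anion, which pairs with the achiral cation and selects one helical sense of closure, so the racemic acetal centre of 13 is erased and both enantiomers converge on (2R,3R). The step needs attack through C3 rather than C4 and productive C2–O3 rather than C2–O1 cleavage: attack through C3 leaves the charge on C4 next to the electron-rich A ring and gives a six-membered ring whereas attack through C4 would be a 5-endo closure, and C2–O1 cleavage is reversible and leads nowhere.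

Step 9
Reactants: 15 (2R,3R)-3,5-bis(TBSO)-2-[4-(TBSO)-3-methoxyphenyl]-7-methoxy-6-(3-methylbut-2-enyl)-2,3-dihydro-4H-chromen-4-one
Product: 16 (2R,3R)-3,5-dihydroxy-2-(4-hydroxy-3-methoxyphenyl)-7-methoxy-6-(3-methylbut-2-enyl)-2,3-dihydro-4H-chromen-4-one
Conditions: HF·pyridine, pyridine, THF, 0 °C → rt
Reagents that add atoms: none
Why: Buffered, mildly acidic fluoride desilylation removes the two aryl and the one secondary alkyl TBS ether in one operation without forming a phenoxide or an enolate, so neither C2 (quinone-methide ring opening) nor C3 (enolisation) should epimerise and the prenyl/5-OH pair should not cyclise.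

## Compound list

1 | 1-(2,6-dihydroxy-4-methoxyphenyl)ethanone | CC(=O)c1c(O)cc(OC)cc1O | starting material
2 | 3-methylbut-2-en-1-ol (prenol) | CC(C)=CCO | starting material
3 | 1-[2-hydroxy-4-methoxy-6-(3-methylbut-2-enyloxy)phenyl]ethanone | CC(=O)c1c(O)cc(OC)cc1OCC=C(C)C | intermediate
4 | 1-[2-(TBSO)-4-methoxy-6-(3-methylbut-2-enyloxy)phenyl]ethanone | CC(=O)c1c(O[Si](C)(C)C(C)(C)C)cc(OC)cc1OCC=C(C)C | intermediate
5 | ortho-dienone, (±)-2-acetyl-3-(TBSO)-5-methoxy-6-(2-methylbut-3-en-2-yl)cyclohexa-2,4-dien-1-one | CC(=O)C1=C(O[Si](C)(C)C(C)(C)C)C=C(OC)C(C(C)(C)C=C)C1=O | intermediate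
6 | para-dienone, (±)-2-acetyl-3-(TBSO)-5-methoxy-4-(3-methylbut-2-enyl)cyclohexa-2,5-dien-1-one | CC(=O)C1=C(O[Si](C)(C)C(C)(C)C)C(CC=C(C)C)C(OC)=CC1=O | intermediate
7 | 1-[2-(TBSO)-6-hydroxy-4-methoxy-3-(3-methylbut-2-enyl)phenyl]ethanone | CC(=O)c1c(O)cc(OC)c(CC=C(C)C)c1O[Si](C)(C)C(C)(C)C | intermediate
8 | 2-hydroxy-1-[2-(TBSO)-6-hydroxy-4-methoxy-3-(3-methylbut-2-enyl)phenyl]ethanone | OCC(=O)c1c(O)cc(OC)c(CC=C(C)C)c1O[Si](C)(C)C(C)(C)C | intermediate
9 | vanillin | COc1cc(C=O)ccc1O | starting material
10 | 4-(TBSO)-3-methoxybenzaldehyde | COc1cc(C=O)ccc1O[Si](C)(C)C(C)(C)C | intermediate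
11 | bis-TMS ether of 8 (aryl OTMS and primary OTMS) | C[Si](C)(C)OCC(=O)c1c(O[Si](C)(C)C)cc(OC)c(CC=C(C)C)c1O[Si](C)(C)C(C)(C)C | intermediate
12 | (±)-6-(TBSO)-2-[4-(TBSO)-3-methoxyphenyl]-8-methoxy-7-(3-methylbut-2-enyl)-2H-1,3-benzodioxepin-5(4H)-one | COc1cc(C2OCC(=O)c3c(O2)cc(OC)c(CC=C(C)C)c3O[Si](C)(C)C(C)(C)C)ccc1O[Si](C)(C)C(C)(C)C | intermediate
13 | (±)-5,6-bis(TBSO)-2-[4-(TBSO)-3-methoxyphenyl]-8-methoxy-7-(3-methylbut-2-enyl)-2H-1,3-benzodioxepine | COc1cc(C2OC=C(O[Si](C)(C)C(C)(C)C)c3c(O2)cc(OC)c(CC=C(C)C)c3O[Si](C)(C)C(C)(C)C)ccc1O[Si](C)(C)C(C)(C)C | intermediate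
14 | ring-opened (E)-aryloxocarbenium ion bearing the (E)-1,2-bis(TBSO)vinyl group, paired with the IDPi anion | COc1cc(/C=[O+]/c2cc(OC)c(CC=C(C)C)c(O[Si](C)(C)C(C)(C)C)c2/C(O[Si](C)(C)C(C)(C)C)=C\O[Si](C)(C)C(C)(C)C)ccc1O[Si](C)(C)C(C)(C)C | intermediate
15 | (2R,3R)-3,5-bis(TBSO)-2-[4-(TBSO)-3-methoxyphenyl]-7-methoxy-6-(3-methylbut-2-enyl)-2,3-dihydro-4H-chromen-4-one (2,3-trans) | COc1cc([C@H]2Oc3cc(OC)c(CC=C(C)C)c(O[Si](C)(C)C(C)(C)C)c3C(=O)[C@@H]2O[Si](C)(C)C(C)(C)C)ccc1O[Si](C)(C)C(C)(C)C | intermediate
16 | (2R,3R)-3,5-dihydroxy-2-(4-hydroxy-3-methoxyphenyl)-7-methoxy-6-(3-methylbut-2-enyl)-2,3-dihydro-4H-chromen-4-one | COc1cc([C@H]2Oc3cc(OC)c(CC=C(C)C)c(O)c3C(=O)[C@@H]2O)ccc1O | target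

## Step count and risks

Total step count: 9. Longest linear sequence: 8 steps (steps 1–4 and 6–9, from 1 to 16).

Steps most likely to fail:

1. **Step 8.** The ionisation may take an unproductive course: C2–O1 cleavage, or loss of the B-ring silyl group to a neutral quinone methide that leaves the chiral pocket. Closure could then become slow or poorly enantioselective, or be overtaken by protodesilylation back to the ketone. The fallback is the known chalcone-epoxide route, setting out from 7 and returning at 16.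
   - The phenol of 7 is capped (MOMCl, i-Pr2NEt) to the methoxymethyl ether F1.
   - LiHMDS aldol addition to 10 gives the β-hydroxy ketone F2, and MsCl/Et3N then DBU gives the (E)-chalcone F3.
   - Juliá–Colonna epoxidation (poly-L-leucine, urea–H2O2, DBU, THF), a nucleophilic epoxidation that ignores the prenyl alkene, gives the (αR,βS)-epoxy ketone F4.
   - Dilute HCl in MeOH removes the MOM group, and the freed phenol opens the epoxide at the benzylic carbon with inversion. This gives the 5,4′-bis-silylated (2R,3R)-dihydroflavonol F5, which the conditions of step 9 convert into 16.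

2. **Step 6.** Intermolecular acetalisation through the more nucleophilic primary silyl ether may outrun closure of the seven-membered ring, or the labile aryl alkyl acetal may ionise and hydrolyse during work-up. The fallback sets out from 8 (with 10) and returns at 12, reaching the acetal carbon by oxidation instead of condensation.
   - NaBH4 reduces 10 to the benzyl alcohol F6, and Cl3CCN/DBU gives the trichloroacetimidate F7.
   - La(OTf)3-catalysed benzylation of the primary OH of 8 (the chelated phenol stays inert) gives the benzyl ether F8.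
   - DDQ with 4 Å sieves in CH2Cl2 at 0 °C abstracts hydride from the electron-rich benzyl ether, and the neighbouring phenol captures the oxocarbenium ion to give 12 (oxidative acetal formation as known for p-alkoxybenzyl ethers).

3. **Step 4.** The aryl silyl group may migrate to the new alkoxide, the sulfonimine by-product may capture the unhindered enolate, or over-oxidation may occur. The fallback sets out from 4 and returns at 8. The oxygen is introduced by epoxidation of an enol silane before the phenol is freed.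
   - TBSOTf/Et3N converts 4 into the enol silane F9.
   - Rubottom oxidation (mCPBA, 1.0 equiv, NaHCO3, CH2Cl2, −20 °C) takes the far more electron-rich enol silane ahead of the allyl-ether alkene and gives the α-silyloxy ketone F10.
   - The conditions of step 3 give the rearranged phenol F11.
   - CSA in MeOH at 0 °C cleaves only the primary alkyl silyl ether to give 8.

## Further compounds

F1 | step 8 | 1-[2-(TBSO)-4-methoxy-6-(methoxymethoxy)-3-(3-methylbut-2-enyl)phenyl]ethanone | CC(=O)c1c(OCOC)cc(OC)c(CC=C(C)C)c1O[Si](C)(C)C(C)(C)C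
F2 | step 8 | (±)-3-hydroxy-3-[4-(TBSO)-3-methoxyphenyl]-1-[2-(TBSO)-4-methoxy-6-(methoxymethoxy)-3-(3-methylbut-2-enyl)phenyl]propan-1-one | COc1cc(C(O)CC(=O)c2c(OCOC)cc(OC)c(CC=C(C)C)c2O[Si](C)(C)C(C)(C)C)ccc1O[Si](C)(C)C(C)(C)C
F3 | step 8 | (E)-3-[4-(TBSO)-3-methoxyphenyl]-1-[2-(TBSO)-4-methoxy-6-(methoxymethoxy)-3-(3-methylbut-2-enyl)phenyl]prop-2-en-1-one | COc1cc(/C=C/C(=O)c2c(OCOC)cc(OC)c(CC=C(C)C)c2O[Si](C)(C)C(C)(C)C)ccc1O[Si](C)(C)C(C)(C)C
F4 | step 8 | (2R,3S)-trans-2,3-epoxy ketone of F3 | O=C([C@@H]1O[C@H]1c2ccc(O[Si](C)(C)C(C)(C)C)c(OC)c2)c3c(OCOC)cc(OC)c(CC=C(C)C)c3O[Si](C)(C)C(C)(C)C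
F5 | step 8 | (2R,3R)-5-(TBSO)-2-[4-(TBSO)-3-methoxyphenyl]-3-hydroxy-7-methoxy-6-(3-methylbut-2-enyl)-2,3-dihydro-4H-chromen-4-one | COc1cc([C@H]2Oc3cc(OC)c(CC=C(C)C)c(O[Si](C)(C)C(C)(C)C)c3C(=O)[C@@H]2O)ccc1O[Si](C)(C)C(C)(C)C
F6 | step 6 | [4-(TBSO)-3-methoxyphenyl]methanol | COc1cc(CO)ccc1O[Si](C)(C)C(C)(C)C
F7 | step 6 | 4-(TBSO)-3-methoxybenzyl 2,2,2-trichloroacetimidate | COc1cc(COC(=N)C(Cl)(Cl)Cl)ccc1O[Si](C)(C)C(C)(C)C
F8 | step 6 | 2-[4-(TBSO)-3-methoxybenzyloxy]-1-[2-(TBSO)-6-hydroxy-4-methoxy-3-(3-methylbut-2-enyl)phenyl]ethanone | COc1cc(COCC(=O)c2c(O)cc(OC)c(CC=C(C)C)c2O[Si](C)(C)C(C)(C)C)ccc1O[Si](C)(C)C(C)(C)C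
F9 | step 4 | 1-(TBSO)-1-[2-(TBSO)-4-methoxy-6-(3-methylbut-2-enyloxy)phenyl]ethene | C=C(O[Si](C)(C)C(C)(C)C)c1c(O[Si](C)(C)C(C)(C)C)cc(OC)cc1OCC=C(C)C
F10 | step 4 | 2-(TBSO)-1-[2-(TBSO)-4-methoxy-6-(3-methylbut-2-enyloxy)phenyl]ethanone | CC(C)(C)[Si](C)(C)OCC(=O)c1c(O[Si](C)(C)C(C)(C)C)cc(OC)cc1OCC=C(C)C
F11 | step 4 | 2-(TBSO)-1-[2-(TBSO)-6-hydroxy-4-methoxy-3-(3-methylbut-2-enyl)phenyl]ethanone | CC(C)(C)[Si](C)(C)OCC(=O)c1c(O)cc(OC)c(CC=C(C)C)c1O[Si](C)(C)C(C)(C)C
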